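**Retrosynthetic overview**
- Rings: A = methoxy-bearing arene, B = para-phenylene, C = phenol ring, D = meta-phenylene. Target 16 comes from macrocyclic sulfone 15 by reductive removal of a phenylsulfonyl group.
- The 19-membered ring (the only ring formed; all four arenes are bought) is closed last, at the ArCH2–CH2Ar bond between rings B and C, from the open bis-sulfone phenol 13.
- Enabling feature: the free OH of ring C is para to the ring-C bridge CH2, so ring C can be unmasked as a p-quinone methide with that carbon as its exocyclic electrophilic methylene. The ring-B bridge carbon is para only to an aryl ether oxygen, cannot quinoidise, and acts as an α-sulfonyl carbanion.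
- 13 comes from ester-aldehyde 9 by global reduction, bromination, sulfinate displacement and O-debenzylation. 9 comes from B-alkyl Suzuki coupling of styrene 4 (rings A–O–B) with aryl bromide 7 (rings C–O–D), which builds the D–CH2CH2–A bridge.
- Each diaryl ether comes from a copper-mediated C–O coupling: isovanillin + methyl 4-bromobenzoate, and 4-(benzyloxy)-3-hydroxybenzaldehyde + (3-bromophenyl)boronic acid.

Key step: step 9

Remark: the target is achiral; the only stereocentre on the route (the sulfonyl-bearing carbon of 15) should form as a racemate and is erased in step 10.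

**Route**

Step 1
Reactants: 1 isovanillin (3-hydroxy-4-methoxybenzaldehyde); 2 methyl 4-bromobenzoate
Product: 3 methyl 4-(5-formyl-2-methoxyphenoxy)benzoate
Conditions: CuI (10 mol%), N,N-dimethylglycine·HCl (30 mol%), Cs2CO3, 1,4-dioxane, 90 °C
Reagents that add atoms: none
Why: Ullmann-type Cu(I)-catalysed diaryl ether synthesis, in which the electron-poor aryl bromide should couple readily with the isovanillin phenoxide while the aldehyde and methyl ester are inert to Cs2CO3 in dry dioxane.

Step 2
Reactants: 3 methyl 4-(5-formyl-2-methoxyphenoxy)benzoate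
Product: 4 methyl 4-(5-ethenyl-2-methoxyphenoxy)benzoate
Conditions: Ph3PCH3Br (1.15 equiv), KOtBu (1.1 equiv), THF, 0 °C to rt
Reagents that add atoms: methyltriphenylphosphonium bromide, C[P+](c1ccccc1)(c1ccccc1)c1ccccc1.[Br-]
Why: Wittig methylenation, in which the non-stabilised ylide should react with the aromatic aldehyde far faster than with the methyl ester at 0 °C.

Step 3
Reactants: 5 4-(benzyloxy)-3-hydroxybenzaldehyde; 6 (3-bromophenyl)boronic acid
Product: 7 4-(benzyloxy)-3-(3-bromophenoxy)benzaldehyde
Conditions: Cu(OAc)2 (20 mol%), pyridine, 4 Å MS, CH2Cl2, O2 (balloon), rt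
Reagents that add atoms: none
Why: Chan–Lam oxidative O-arylation of a phenol with an arylboronic acid at room temperature, which should leave the aryl C–Br bond, the aldehyde and the benzyl ether untouched.

Step 4
Reactants: 4 methyl 4-(5-ethenyl-2-methoxyphenoxy)benzoate; 7 4-(benzyloxy)-3-(3-bromophenoxy)benzaldehyde
Product: 9 methyl 4-[5-[2-[3-[2-(benzyloxy)-5-formylphenoxy]phenyl]ethyl]-2-methoxyphenoxy]benzoate, via alkyl-9-BBN borane 8 (not isolated)
Conditions: 4, 9-BBN, THF, 0 °C to rt; then 7, Pd(dppf)Cl2 (5 mol%), aq. K3PO4, DMF, 60 °C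
Reagents that add atoms: none
Why: anti-Markovnikov hydroboration of the styrene with 9-BBN followed by B-alkyl Suzuki–Miyaura coupling with the aryl bromide should give the saturated D–CH2CH2–A bridge directly, the ester being inert to 9-BBN and any aldehyde reduced by residual borane converging in step 5.

Step 5
Reactants: 9 methyl 4-[5-[2-[3-[2-(benzyloxy)-5-formylphenoxy]phenyl]ethyl]-2-methoxyphenoxy]benzoate
Product: 10 [4-(benzyloxy)-3-[3-[2-[3-[4-(hydroxymethyl)phenoxy]-4-methoxyphenyl]ethyl]phenoxy]phenyl]methanol
Conditions: LiAlH4, THF, 0 °C to rt; Fieser work-up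
Reagents that add atoms: none
Why: LiAlH4 hydride reduction should convert the methyl ester and the aldehyde into the two benzylic alcohols in one operation, all ethers being inert.

Step 6
Reactants: 10 [4-(benzyloxy)-3-[3-[2-[3-[4-(hydroxymethyl)phenoxy]-4-methoxyphenyl]ethyl]phenoxy]phenyl]methanol
Product: 11 1-(benzyloxy)-4-(bromomethyl)-2-[3-[2-[3-[4-(bromomethyl)phenoxy]-4-methoxyphenyl]ethyl]phenoxy]benzene
Conditions: PBr3, CH2Cl2, 0 °C; used without chromatography
Reagents that add atoms: phosphorus tribromide, BrP(Br)Br
Why: conversion of benzylic alcohols into bromides with PBr3 (SN2 on the phosphite ester) should proceed at 0 °C without affecting the aryl, methyl or benzyl ethers.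

Step 7
Reactants: 11 1-(benzyloxy)-4-(bromomethyl)-2-[3-[2-[3-[4-(bromomethyl)phenoxy]-4-methoxyphenyl]ethyl]phenoxy]benzene
Product: 12 1-(benzyloxy)-4-[(phenylsulfonyl)methyl]-2-[3-[2-[4-methoxy-3-[4-[(phenylsulfonyl)methyl]phenoxy]phenyl]ethyl]phenoxy]benzene
Conditions: PhSO2Na (3 equiv), DMF, rt to 50 °C
Reagents that add atoms: sodium benzenesulfinate, [Na+].[O-]S(=O)c1ccccc1
Why: SN2 S-alkylation of the ambident sulfinate anion by the two benzylic bromides should give both benzylic sulfones, the soft sulfur attacking the soft benzylic carbon.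

Step 8
Reactants: 12 1-(benzyloxy)-4-[(phenylsulfonyl)methyl]-2-[3-[2-[4-methoxy-3-[4-[(phenylsulfonyl)methyl]phenoxy]phenyl]ethyl]phenoxy]benzene
Product: 13 2-[3-[2-[4-methoxy-3-[4-[(phenylsulfonyl)methyl]phenoxy]phenyl]ethyl]phenoxy]-4-[(phenylsulfonyl)methyl]phenol
Conditions: H2 (1 atm), 10% Pd/C, THF–MeOH, rt
Reagents that add atoms: none
Why: catalytic hydrogenolysis of the benzyl aryl ether should free the ring-C phenol while sulfones, diaryl ethers and the methyl ether are inert, and the p-hydroxybenzyl sulfone is stable in the absence of base.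

Step 9
Reactants: 13 2-[3-[2-[4-methoxy-3-[4-[(phenylsulfonyl)methyl]phenoxy]phenyl]ethyl]phenoxy]-4-[(phenylsulfonyl)methyl]phenol
Product: 15 racemic macrocyclic sulfone (target 16 carrying a phenylsulfonyl group on the bridge carbon attached to ring B), via p-quinone methide 14 (not isolated)
Conditions: KHMDS (2.1 equiv), THF (1–2 mM), −78 °C to rt (40 °C if needed); aq. NH4Cl
Reagents that add atoms: none
Why: Proposed new method: KHMDS should first form the ring-C phenoxide and then the α-sulfonyl carbanion at the ring-B benzylic carbon (the ring-C CH2SO2Ph is deactivated by the para-phenoxide); on warming the phenoxide should expel benzenesulfinate from its para benzylic carbon (vinylogous E1cB, 1,6-elimination) to give p-quinone methide 14, whose exocyclic methylene is attacked by the tethered carbanion with re-aromatisation of ring C. The closest known reaction types are base-triggered generation of quinone methides from (arylsulfonyl)methyl phenols, 1,6-conjugate addition of stabilised carbanions to p-quinone methides, and macrocyclising benzylation of α-sulfonyl carbanions. The 19-membered ring closes by a 19-endo-trig 1,6-conjugate addition, both carbons of the attacked exocyclic C=C ending up in the new ring. The only new stereocentre, the sulfonyl-bearing benzylic carbon, is uncontrolled (racemate) and is erased in step 10. The step needs chemoselection between two identical CH2SO2Ph groups, which the free hydroxyl para to only one of them secures, since the ring-B oxygen is an aryl ether and cannot quinoidise. It also needs ring closure to beat oligomerisation, which is addressed by 1–2 mM dilution and by each quinone methide being formed already carrying its carbanion partner.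

Step 10
Reactants: 15 racemic macrocyclic sulfone
Product: 16 CNP0132125.0 (19-membered macrocycle: ring A 4-methoxy-1,3-phenylene, ring B 1,4-phenylene, ring C 4-hydroxy-1,3-phenylene, ring D 1,3-phenylene, joined by two O and two CH2CH2 links)
Conditions: Mg turnings (excess, I2-activated), MeOH–THF, 50 °C; aq. NH4Cl
Reagents that add atoms: none
Why: dissolving-metal reductive desulfonylation (single-electron transfer to the aryl sulfone, C–S cleavage to the stabilised benzylic radical/anion, protonation by methanol) should remove the activating group and the transient stereocentre without reducing the diaryl ethers, the phenol or the methyl ether.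

**Compound list**
1 | isovanillin (3-hydroxy-4-methoxybenzaldehyde) | COc1ccc(C=O)cc1O | starting material
2 | methyl 4-bromobenzoate | COC(=O)c1ccc(Br)cc1 | starting material
3 | methyl 4-(5-formyl-2-methoxyphenoxy)benzoate | COC(=O)c1ccc(Oc2cc(C=O)ccc2OC)cc1 | intermediate
4 | methyl 4-(5-ethenyl-2-methoxyphenoxy)benzoate | COC(=O)c1ccc(Oc2cc(C=C)ccc2OC)cc1 | intermediate
5 | 4-(benzyloxy)-3-hydroxybenzaldehyde | O=Cc1ccc(OCc2ccccc2)c(O)c1 | starting material
6 | (3-bromophenyl)boronic acid | OB(O)c1cccc(Br)c1 | starting material
7 | 4-(benzyloxy)-3-(3-bromophenoxy)benzaldehyde | O=Cc1ccc(OCc2ccccc2)c(Oc2cccc(Br)c2)c1 | intermediate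
8 | methyl 4-[5-[2-(9-borabicyclo[3.3.1]nonan-9-yl)ethyl]-2-methoxyphenoxy]benzoate (not isolated) | COC(=O)c1ccc(Oc2cc(CCB3C4CCCC3CCC4)ccc2OC)cc1 | intermediate
9 | methyl 4-[5-[2-[3-[2-(benzyloxy)-5-formylphenoxy]phenyl]ethyl]-2-methoxyphenoxy]benzoate | COC(=O)c1ccc(Oc2cc(CCc3cccc(Oc4cc(C=O)ccc4OCc4ccccc4)c3)ccc2OC)cc1 | intermediate
10 | [4-(benzyloxy)-3-[3-[2-[3-[4-(hydroxymethyl)phenoxy]-4-methoxyphenyl]ethyl]phenoxy]phenyl]methanol | OCc1ccc(Oc2cc(CCc3cccc(Oc4cc(CO)ccc4OCc4ccccc4)c3)ccc2OC)cc1 | intermediate
11 | 1-(benzyloxy)-4-(bromomethyl)-2-[3-[2-[3-[4-(bromomethyl)phenoxy]-4-methoxyphenyl]ethyl]phenoxy]benzene | BrCc1ccc(Oc2cc(CCc3cccc(Oc4cc(CBr)ccc4OCc4ccccc4)c3)ccc2OC)cc1 | intermediate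
12 | 1-(benzyloxy)-4-[(phenylsulfonyl)methyl]-2-[3-[2-[4-methoxy-3-[4-[(phenylsulfonyl)methyl]phenoxy]phenyl]ethyl]phenoxy]benzene | O=S(=O)(Cc1ccc(Oc2cc(CCc3cccc(Oc4cc(CS(=O)(=O)c5ccccc5)ccc4OCc4ccccc4)c3)ccc2OC)cc1)c1ccccc1 | intermediate
13 | 2-[3-[2-[4-methoxy-3-[4-[(phenylsulfonyl)methyl]phenoxy]phenyl]ethyl]phenoxy]-4-[(phenylsulfonyl)methyl]phenol | COc1ccc(CCc2cccc(Oc3cc(CS(=O)(=O)c4ccccc4)ccc3O)c2)cc1Oc1ccc(CS(=O)(=O)c2ccccc2)cc1 | intermediate
14 | p-quinone methide of 13 (ring C as 4-methylidene-cyclohexa-2,5-dienone bearing the ring-D aryloxy group at C-2; drawn in its C–H form, present in the flask as the potassium α-sulfonyl carbanion at the ring-B benzylic carbon; not isolated) | COc1ccc(CCc2cccc(OC3=CC(=C)C=CC3=O)c2)cc1Oc1ccc(CS(=O)(=O)c2ccccc2)cc1 | intermediate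
15 | racemic macrocyclic sulfone (16 with PhSO2 on the bridge carbon attached to ring B) | COc1ccc2cc1Oc1ccc(cc1)C(S(=O)(=O)c1ccccc1)Cc1ccc(O)c(c1)Oc1cccc(c1)CC2 | intermediate
16 | CNP0132125.0 | COc1ccc2cc1Oc1ccc(cc1)CCc1ccc(O)c(c1)Oc1cccc(c1)CC2 | target

**Step count and risks**

Total steps: 10. Longest linear sequence: 9 steps (1 → 3 → 4 → 9 → 10 → 11 → 12 → 13 → 15 → 16; the branch from 5 joins at step 4).

Steps most likely to fail:

1. Step 9 (Proposed new method). The quinone methide may be captured by a second molecule (oligomerisation), or sulfinate expulsion from the dianion may be too slow for clean ring closure. The fallback uses known chemistry and sets out from diol 10. Oxidation with MnO2 in CH2Cl2 should give the dialdehyde F1. Intramolecular McMurry coupling (TiCl4, Zn, pyridine, THF, reflux, syringe-pump high dilution) should form the same benzylic carbon–carbon bond as a C=C and give the macrocyclic stilbene benzyl ether F2 as an E/Z mixture. Hydrogenation (H2, Pd/C, EtOAc–MeOH) should then saturate the alkene and cleave the benzyl ether in one operation, rejoining the route at target 16.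

2. Step 4. Slow transmetalation of the alkylborane, β-hydride elimination from the alkyl–palladium species, or consumption of the aldehyde by the borane may erode the coupling. The fallback sets out from 4 and 7. A Mizoroki–Heck reaction (Pd(OAc)2, P(o-tol)3, Et3N, DMF, 100 °C) should give the (E)-stilbene F3. Chemoselective alkene hydrogenation (H2, Pd/C poisoned with Ph2S, EtOAc, rt, conditions that spare benzyl ethers and aromatic aldehydes) should then return to the route at 9.

3. Step 3. Protodeboronation or oxidative homocoupling of the boronic acid, together with the hindered ortho-benzyloxy phenol, may limit conversion in the oxidative coupling. The fallback sets out from 5 and changes the coupling manifold. A Cu(I)-catalysed Ullmann etherification with commercial 1-bromo-3-iodobenzene (2 equiv; CuI, N,N-dimethylglycine, Cs2CO3, dioxane, 80 °C) should react preferentially at the C–I bond and give 7 directly. It makes no new compound (F0).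

Further compounds
F1 | step 9 | 4-(benzyloxy)-3-[3-[2-[3-(4-formylphenoxy)-4-methoxyphenyl]ethyl]phenoxy]benzaldehyde | O=Cc1ccc(Oc2cc(CCc3cccc(Oc4cc(C=O)ccc4OCc4ccccc4)c3)ccc2OC)cc1
F2 | step 9 | macrocyclic stilbene benzyl ether (O-benzyl 16 with CH=CH in place of the B–C bridge CH2CH2, E/Z mixture) | COc1ccc2cc1Oc1ccc(cc1)C=Cc1ccc(OCc3ccccc3)c(c1)Oc1cccc(c1)CC2
F3 | step 4 | methyl 4-[5-[(E)-2-[3-[2-(benzyloxy)-5-formylphenoxy]phenyl]ethenyl]-2-methoxyphenoxy]benzoate | COC(=O)c1ccc(Oc2cc(/C=C/c3cccc(Oc4cc(C=O)ccc4OCc4ccccc4)c3)ccc2OC)cc1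
F0 | step 3 | none | none
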